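The vessel was a closed, stirred flask in which a solid substrate fed a solution, and there the dissolved substrate met the reagent to make target. Nothing was dissolved at the start.

common to all: reagent 1.05 equiv

|  | solid substrate | remark | time |
|---|---|---|---|
| alpha | 0.067 M | run made earlier |  |
| theta | 0.15 M | run made earlier |  |
| flask | 0.10 M |  | 80 min |

| run | time / min | target / % | dissolved substrate / % |
|---|---|---|---|
| alpha | 10.0 | 0.2 | 30.7 |
| alpha | 30.0 | 7.4 | 49.0 |
| alpha | 50.0 | 12.5 | 53.6 |
| alpha | 80.0 | 16.4 | 45.0 |
| theta | 10.0 | 2.2 | 13.9 |
| theta | 30.0 | 7.4 | 21.2 |
| theta | 50.0 | 11.3 | 22.8 |
| theta | 80.0 | 16.0 | 24.0 |

(scatter of a reading: 0.5 percentage points)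

- the target standing at 80 min, as a percentage of the solid substrate charged
- concentration of dissolved substrate in solution at 40 min, in percent of saturation
- the change that raises the amount of target at 80 min, in percent of the solid substrate charged most ("none" if none brings more than 2 percentage points) (amber / violet / teal / none)
- amount of target at 80 min, in percent of the solid substrate charged, after teal

- solid, in amounts per volume of the solution: solid substrate
- at the start none of the solid substrate is in solution
- dissolved substrate means what is dissolved; the solid is not counted in it

- amber: doubling the dissolution coefficient of the solid substrate, all else as stated
- violet: doubling the amount of reagent, all else as stated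
- teal: doubling the solubility of the solid substrate, all else as stated

From the two target readings at 80 min I reckoned 519 min. This is the reagent clock, the time in which the reagent charge would turn wholly into target at the net average pace of those runs over that time.

I took two extreme versions. With lavish solid the solution stays at its plateau, the clock is the same for any charge, and the reagent scales with the charge, so the target share does not depend on the charge. Alpha and theta support this: their charges differed by a factor of 2.24, yet their shares differed by 0.4 percentage points against a scatter of 0.5 points. With scant solid the whole charge dissolves below the plateau, the clock stretches, and the share falls in proportion to the charge.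

Theta's last dissolved reading, counted on this flask's charge, is 36.0%, less than the whole charge. The flask's charge also lies between alpha's and theta's, so it stands on the lavish side. I committed to 16.2%.

The forecast gave 16.2%, 76% of saturation, violet as the best change, and 27% after teal: “Doubling solubility exhausts the solid by about 45 min, giving about 27%.”

The flask gave 16.9%, a clock of 497 min, with 75.4% of saturation and violet best at a gain of 15 points; teal gave 20.7%, below the forecast's 27%.

    dissolved substrate + reagent ⇌ target (K = 8.90 M⁻¹, k = 6.70 M⁻¹ h⁻¹)
    2 dissolved substrate → side product (k = 10.0 M⁻¹ h⁻¹)
    solid substrate ⇌ dissolved substrate, rate k3*(cs3 - [dissolved substrate]) while solid is left; crystals form when [dissolved substrate] > cs3 (solubility = 45.0 mM, k = 4.00 h⁻¹)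

At 80.0 min this flask still held 21.1% as solid. In the neighbour flask with 0.025 M of solid substrate, the plateau is 144% of the charge, which is the scant version, and the clock stretched in proportion gives 11.2%. That neighbour held 0% as solid and 9.46% as target.

The data are simulated for an exercise; the scatter is artificial.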